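**Plan**

Target locants used below: C1 = C(CH3)Cl, C2 = CHCl, C3 = CH2, C4 = CHBr, C5 = quaternary carbon, C6 = CH2.
Retrosynthesis: the cis C1–Cl/C2–Cl pair goes back to the epoxide of a C1=C2 ring alkene, the alkene to a C2 ketone, and the bromoethenyl group to an aldehyde.
The cyclohexanone is then cut at C1–C6 and C4–C5 in one retro-[4+2] step into 2-methylprop-2-enal and a (1E,3Z)-1-bromo-3-silyloxypenta-1,3-diene.
Enabling feature: in the only ring, C1–C2–C3–C4 carry CH3 at one end, Br at the other and a heteroatom on C2 (a 1-bromo-3-oxy diene at ketone level), and C6–C5 is the CH2=C(CH3) unit of an enal; the neopentylic C4–Br bond, which substitution chemistry cannot make cleanly, arrives on the diene.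
Forward: diene (3 steps), catalytic enantioselective Diels–Alder reaction that forms the ring, Takai olefination, ketone to alcohol to alkene, epoxidation, deoxydichlorination.
Stereochemistry: C5 from the chiral catalyst; C4 from the endo rule and the E bromoalkene; C1 and C2 from epoxidation anti to Br and bromoethenyl, then two inversions.

Key step: step 4

Assumption: the (R)-oxazaborolidinium catalyst is taken to expose the Si face at the α-carbon of 2-methylprop-2-enal, as in the accepted model for 2-substituted acroleins; if the sense were opposite, the (S)-catalyst would be used with no other change.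

**Route**

Step 1
Reactants: 1 pent-1-yn-3-ol (racemic)
Product: 2 pent-1-yn-3-one
Conditions: IBX (2-iodoxybenzoic acid), EtOAc, 75 °C
Reagents that add atoms: none
Why: Hypervalent-iodine oxidation of a secondary propargylic alcohol should give the ynone without touching the terminal alkyne, and the only stereocentre disappears.

Step 2
Reactants: 2 pent-1-yn-3-one
Product: 4 (E)-1-bromopent-1-en-3-one, via (Z)-1-bromopent-1-en-3-one 3 (not isolated)
Conditions: HBr (33 % in AcOH, 1.05 equiv), CH2Cl2, 0 °C to rt
Reagents that add atoms: hydrogen bromide, Br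
Why: Conjugate hydrobromination of an ynone (anti addition gives the Z bromoenone first), after which acid-mediated addition–elimination of bromide should equilibrate it to the more stable E isomer.

Step 3
Reactants: 4 (E)-1-bromopent-1-en-3-one
Product: 5 {[(1E,3Z)-1-bromopenta-1,3-dien-3-yl]oxy}tri(propan-2-yl)silane
Conditions: i-Pr3SiOTf, i-Pr2NEt, CH2Cl2, −78 to 0 °C
Reagents that add atoms: triisopropylsilyl trifluoromethanesulfonate, CC(C)[Si](OS(=O)(=O)C(F)(F)F)(C(C)C)C(C)C
Why: Soft enolisation (silyl triflate and hindered amine) of a ketone that can enolise only toward its ethyl group should give the Z silyl enol ether, that is the diene with CH3 on the outside, while the hindered base avoids addition–elimination at the bromoalkene.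

Step 4
Reactants: 5 {[(1E,3Z)-1-bromopenta-1,3-dien-3-yl]oxy}tri(propan-2-yl)silane, 6 2-methylprop-2-enal (methacrolein)
Product: 8 (1S,2S,5S)-2-bromo-1,5-dimethyl-4-oxocyclohexane-1-carbaldehyde, via silyl enol ether cycloadduct 7 (not isolated)
Conditions: (R)-3,3-diphenyl-1-(2-methylphenyl)tetrahydro-1H,3H-pyrrolo[1,2-c][1,3,2]oxazaborole (20 mol %), Tf2NH (20 mol %), CH2Cl2, −78 °C; then 48 % aq. HF, MeCN, 0 °C
Reagents that add atoms: none
Why: Proposed new method: the protonated oxazaborolidine binds the formyl oxygen of 6 and the 2-silyloxy diene 5 adds to the C=C bond in a concerted but asynchronous [4+2] cycloaddition, the CH(CH3) enol-ether terminus bonding first to the CH2 carbon of the enal and the CHBr terminus then to its α-carbon; the closest known reaction type is the oxazaborolidinium-catalysed Diels–Alder reaction of 2-silyloxy-1,3-dienes (and the cycloadditions of 1-alkoxy-3-silyloxy dienes) with 2-substituted acroleins, and the new element is a bromine on the diene terminus that has to survive as an allylic bromide. The six-membered ring is closed by an intermolecular suprafacial [4πs+2πs] cycloaddition that makes the C1–C6 and C4–C5 bonds (target locants) together, so no Baldwin-type ring closure is involved. The quaternary centre is set by the catalyst, which shields one face of the bound s-trans enal so that the diene reaches the Si face of the α-carbon; the CHBr centre is set by the E geometry of the bromoalkene and the endo transition state (formyl under the diene), which puts Br cis to CHO; the CH(CH3) centre, erased in step 7, follows from the Z enol ether. The step needs regio-, endo- and chemoselectivity: the silyloxy group on the inner diene carbon makes the methyl-bearing terminus the nucleophilic one (para orientation, reinforced by the ortho preference of the 1-bromo group), its bulk disfavours the methyl-endo transition state, and −78 °C with the weakly nucleophilic Tf2N− counter-ion keeps the vinylogous α-bromo ether 7 from ionising. Aqueous HF then protonates 7 at carbon and removes the silyl group under non-basic conditions, so the β-bromo ketone 8 forms without passing through an enolate that could expel bromide.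

Step 5
Reactants: 8 (1S,2S,5S)-2-bromo-1,5-dimethyl-4-oxocyclohexane-1-carbaldehyde
Product: 9 (2S,4S,5S)-5-bromo-4-[(E)-2-bromoethenyl]-2,4-dimethylcyclohexan-1-one
Conditions: CrBr2, CHBr3, THF, 0 °C to rt
Reagents that add atoms: bromoform, BrC(Br)Br
Why: Takai olefination, in which the gem-dichromium reagent formed from CHBr3 and divalent chromium should add only to the aldehyde and give the E bromoalkene; CrBr2 in place of CrCl2 avoids Br/Cl exchange and the non-basic medium spares the β-bromo ketone.

Step 6
Reactants: 9 (2S,4S,5S)-5-bromo-4-[(E)-2-bromoethenyl]-2,4-dimethylcyclohexan-1-one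
Product: 10 (1R,2S,4S,5S)-5-bromo-4-[(E)-2-bromoethenyl]-2,4-dimethylcyclohexan-1-ol
Conditions: LiBH(s-Bu)3 (L-Selectride), THF, −78 °C; then H2O
Reagents that add atoms: none
Why: Hydride reduction with a bulky borohydride should come from the equatorial direction (the axial path is also blocked by the axial C–Br bond) and give the axial alcohol cis to the neighbouring methyl group, as 2-methylcyclohexanone gives cis-2-methylcyclohexanol; a methyl epimer would give the same cis relationship and so converges in step 7.

Step 7
Reactants: 10 (1R,2S,4S,5S)-5-bromo-4-[(E)-2-bromoethenyl]-2,4-dimethylcyclohexan-1-ol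
Product: 11 (4S,5S)-4-bromo-5-[(E)-2-bromoethenyl]-1,5-dimethylcyclohex-1-ene
Conditions: Ph2S[OC(CF3)2Ph]2 (Martin sulfurane), CH2Cl2, 0 °C to rt
Reagents that add atoms: none
Why: Anti (E2-type) elimination of the alkoxysulfonium intermediate, in which the axial C–O bond is antiperiplanar to the tertiary C–H of the CH(CH3) carbon, should give the trisubstituted (Zaitsev) ring alkene under neutral conditions that leave both C–Br bonds alone.

Step 8
Reactants: 11 (4S,5S)-4-bromo-5-[(E)-2-bromoethenyl]-1,5-dimethylcyclohex-1-ene
Product: 12 (1R,3S,4S,6S)-4-bromo-3-[(E)-2-bromoethenyl]-1,3-dimethyl-7-oxabicyclo[4.1.0]heptane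
Conditions: mCPBA, NaHCO3, CH2Cl2, 0 °C
Reagents that add atoms: meta-chloroperoxybenzoic acid, OOC(=O)c1cccc(Cl)c1
Why: Prilezhaev epoxidation of the electron-rich trisubstituted ring alkene (the bromoalkene is deactivated), where the peracid should approach the half-chair anti to the axial bromoethenyl group and to Br, so the oxirane forms on the face of the methyl group of the quaternary carbon.

Step 9
Reactants: 12 (1R,3S,4S,6S)-4-bromo-3-[(E)-2-bromoethenyl]-1,3-dimethyl-7-oxabicyclo[4.1.0]heptane
Product: 14 (1S,2R,4S,5S)-4-bromo-5-[(E)-2-bromoethenyl]-1,2-dichloro-1,5-dimethylcyclohexane, via alkoxyphosphonium chloride 13 (not isolated)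
Conditions: Ph3PCl2, toluene, 80 °C
Reagents that add atoms: dichlorotriphenylphosphorane, ClP(Cl)(c1ccccc1)(c1ccccc1)c1ccccc1
Why: Deoxydichlorination of an epoxide with Ph3PCl2 by double inversion, in which chloride opens the P-activated oxirane at the tertiary carbon with inversion and a second chloride displaces Ph3P=O from the secondary carbon with inversion, so both chlorines should end cis to each other and cis to Br and the bromoethenyl group.

**Compound list**

1 | pent-1-yn-3-ol (racemic) | CCC(O)C#C | starting material
2 | pent-1-yn-3-one | CCC(=O)C#C | intermediate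
3 | (Z)-1-bromopent-1-en-3-one (not isolated) | CCC(=O)/C=C\Br | intermediate
4 | (E)-1-bromopent-1-en-3-one | CCC(=O)/C=C/Br | intermediate
5 | {[(1E,3Z)-1-bromopenta-1,3-dien-3-yl]oxy}tri(propan-2-yl)silane | Br/C=C/C(O[Si](C(C)C)(C(C)C)C(C)C)=C/C | intermediate
6 | 2-methylprop-2-enal (methacrolein) | CC(=C)C=O | starting material
7 | (1S,2S,5S)-2-bromo-1,5-dimethyl-4-{[tri(propan-2-yl)silyl]oxy}cyclohex-3-ene-1-carbaldehyde (not isolated; Br, CHO and the ring CH3 at C5 all cis) | C[C@H]1C[C@@](C)(C=O)[C@@H](Br)C=C1O[Si](C(C)C)(C(C)C)C(C)C | intermediate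
8 | (1S,2S,5S)-2-bromo-1,5-dimethyl-4-oxocyclohexane-1-carbaldehyde | C[C@H]1C[C@@](C)(C=O)[C@@H](Br)CC1=O | intermediate
9 | (2S,4S,5S)-5-bromo-4-[(E)-2-bromoethenyl]-2,4-dimethylcyclohexan-1-one | C[C@H]1C[C@@](C)(/C=C/Br)[C@@H](Br)CC1=O | intermediate
10 | (1R,2S,4S,5S)-5-bromo-4-[(E)-2-bromoethenyl]-2,4-dimethylcyclohexan-1-ol | C[C@H]1C[C@@](C)(/C=C/Br)[C@@H](Br)C[C@H]1O | intermediate
11 | (4S,5S)-4-bromo-5-[(E)-2-bromoethenyl]-1,5-dimethylcyclohex-1-ene | CC1=CC[C@H](Br)[C@](C)(/C=C/Br)C1 | intermediate
12 | (1R,3S,4S,6S)-4-bromo-3-[(E)-2-bromoethenyl]-1,3-dimethyl-7-oxabicyclo[4.1.0]heptane (oxirane trans to Br and bromoethenyl) | C[C@]12O[C@H]1C[C@H](Br)[C@](C)(/C=C/Br)C2 | intermediate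
13 | {[(1S,2S,4S,5S)-5-bromo-4-[(E)-2-bromoethenyl]-2-chloro-2,4-dimethylcyclohexyl]oxy}triphenylphosphonium chloride (not isolated) | C[C@]1(Cl)C[C@@](C)(/C=C/Br)[C@@H](Br)C[C@@H]1O[P+](c2ccccc2)(c3ccccc3)c4ccccc4.[Cl-] | intermediate
14 | (1S,2R,4S,5S)-4-bromo-5-[(E)-2-bromoethenyl]-1,2-dichloro-1,5-dimethylcyclohexane | C[C@]1(Cl)C[C@@](C)(/C=C/Br)[C@@H](Br)C[C@H]1Cl | target

**Step count and risks**

Total step count: 9. Longest linear sequence: 9 steps (from 1).

Steps most likely to fail:

1. Step 4 (Proposed new method). The allylic bromide of cycloadduct 7 may ionise with help from the enol ether, or the addition may run stepwise (Mukaiyama–Michael, then closure). Either path would erode the cis Br/CHO relationship or lose HBr to an enone.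
Fallback with known chemistry, setting out from 6 and coming back at 8: commercial (E)-1-(dimethylamino)pent-1-en-3-one F1 is silylated (KN(SiMe3)2, t-BuMe2SiCl, THF, −78 °C) to the amino silyloxy diene (1E,3Z)-3-{[tert-butyl(dimethyl)silyl]oxy}-N,N-dimethylpenta-1,3-dien-1-amine F2. F2 undergoes the hydrogen-bond-catalysed enantioselective Diels–Alder reaction with 6 (1-naphthyl-TADDOL, 20 mol %, toluene, −80 °C; the antipode that gives the needed quaternary centre) to the endo cycloadduct (1R,2S,5S)-2-(dimethylamino)-1,5-dimethyl-4-{[tert-butyl(dimethyl)silyl]oxy}cyclohex-3-ene-1-carbaldehyde F3. Aqueous HF in MeCN removes the silyl group and eliminates dimethylamine to give the enone (1R,5S)-1,5-dimethyl-4-oxocyclohex-2-ene-1-carbaldehyde F4. Conjugate addition of HBr (33 % in AcOH, CH2Cl2, 0 °C) then gives 8. In this fallback the CHBr centre is not set by the cycloaddition, so the epimers would be separated and the unwanted one returned to F4 by loss of HBr.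

2. Step 9. The second, invertive displacement occurs at a secondary carbon next to the new tertiary chloride and may be slow. Elimination, or participation of the neighbouring chlorine (net retention, trans-dichloride), could then compete.
Fallback, setting out from 11 and coming back at 14: selenium-catalysed syn-dichlorination of the alkene (PhSeSePh 5 mol %, BnEt3NCl, 1-fluoropyridinium tetrafluoroborate, Me3SiCl, MeCN, rt). Anti selenochlorination places chloride on the tertiary carbon, and chloride then displaces the oxidised selenium group with inversion; the same facial preference as in step 8 is required. This fallback makes no compound outside the list (F0).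

3. Step 7. Elimination may go toward the CH2 group that lies next to CHBr and give the regioisomeric alkene, or HBr may be lost from the axial bromide.
Fallback, setting out from 8 and coming back at 11: thermodynamic enol triflation (Tf2O, 2,6-di-tert-butyl-4-methylpyridine, CH2Cl2, 0 °C) gives (4S,5S)-5-bromo-4-formyl-2,4-dimethylcyclohex-1-en-1-yl trifluoromethanesulfonate F5. Reduction of the triflate (Pd(OAc)2, PPh3, Et3SiH, DMF, 60 °C; zerovalent palladium is formed in the flask) gives (1S,6S)-6-bromo-1,3-dimethylcyclohex-3-ene-1-carbaldehyde F6. Takai olefination (CrBr2, CHBr3, THF) then gives 11. The triflate is reduced before the bromoalkene is present, so no second site for oxidative addition exists.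

Further compounds
F1 | step 4 | (E)-1-(dimethylamino)pent-1-en-3-one | CCC(=O)/C=C/N(C)C
F2 | step 4 | (1E,3Z)-3-{[tert-butyl(dimethyl)silyl]oxy}-N,N-dimethylpenta-1,3-dien-1-amine | CN(C)/C=C/C(O[Si](C)(C)C(C)(C)C)=C/C
F3 | step 4 | (1R,2S,5S)-2-(dimethylamino)-1,5-dimethyl-4-{[tert-butyl(dimethyl)silyl]oxy}cyclohex-3-ene-1-carbaldehyde | C[C@H]1C[C@@](C)(C=O)[C@@H](N(C)C)C=C1O[Si](C)(C)C(C)(C)C
F4 | step 4 | (1R,5S)-1,5-dimethyl-4-oxocyclohex-2-ene-1-carbaldehyde | C[C@H]1C[C@@](C)(C=O)C=CC1=O
F5 | step 7 | (4S,5S)-5-bromo-4-formyl-2,4-dimethylcyclohex-1-en-1-yl trifluoromethanesulfonate | CC1=C(OS(=O)(=O)C(F)(F)F)C[C@H](Br)[C@](C)(C=O)C1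
F6 | step 7 | (1S,6S)-6-bromo-1,3-dimethylcyclohex-3-ene-1-carbaldehyde | CC1=CC[C@H](Br)[C@](C)(C=O)C1
F0 | step 9 | none | none
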